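**Retrosynthetic overview** (ring A = 2,6-dimethoxyphenyl ring, ring B = the hexasubstituted ring)
1. No ring is formed: ring B is bought as 2,6-dimethyl-1,4-benzoquinone 1 and ring A as 2,6-dimethoxybenzaldehyde 2.
2. Diaryl ketone C–C bond (supporting disconnection): photo-acylation of 1 by 2 gives acylhydroquinone 3.
3. Key disconnection, the benzylic CH2–OAc bond: 3 is oxidised to acylquinone 4, which tautomerises to o-quinone methide 5 and takes up acetate to give benzylic acetate 6.
4. Last disconnection, the aryl O–CH3 bond: methylation of the one non-chelated phenol of 6 gives the target 7.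

Assumption: the SMILES contains no stereocentre and ring A is symmetric, so the target is achiral and no enantiomer has to be selected.

**Step 1**
Reactants: 1 2,6-dimethyl-1,4-benzoquinone; 2 2,6-dimethoxybenzaldehyde
Product: 3 (3,6-dihydroxy-2,4-dimethylphenyl)(2,6-dimethoxyphenyl)methanone
Conditions: 2 (3 equiv), hν (450 nm LEDs), PhCF3, rt, Ar
Reagents that add atoms: none
Why: Photo-Friedel–Crafts acylation of a quinone by an aldehyde: the triplet quinone abstracts the formyl hydrogen and the aroyl/semiquinone radical pair collapses at the only unsubstituted ring carbon (C3 and C5 are equivalent), so this atom-economical addition gives one acylhydroquinone, which is photostable through its hydrogen-bonded o-hydroxy ketone; no stereocentre is formed.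

**Step 2**
Reactants: 3 (3,6-dihydroxy-2,4-dimethylphenyl)(2,6-dimethoxyphenyl)methanone
Product: 6 [2-(2,6-dimethoxybenzoyl)-3,6-dihydroxy-5-methylphenyl]methyl acetate, via acylquinone 4 (not isolated), via o-quinone methide 5 (not isolated)
Conditions: PhI(OAc)2 (1.0 equiv), AcOH/MeCN (1:1), rt, 20 min; then Bu4NOAc (0.5 equiv), 40 °C, Ar
Reagents that add atoms: acetic acid, CC(=O)O
Why: Proposed new method: an isomerising (redox-relay) benzylic acetoxylation in which PhI(OAc)2 first oxidises 3 to acylquinone 4; the methyl next to the aroyl group is vinylogous to both a quinone carbonyl and the aroyl carbonyl, so the acetate/acetic acid pair shuttles its proton to the quinone oxygen much faster than that of the other, singly activated methyl and gives o-quinone methide 5, and acetate then adds 1,4 to the exocyclic CH2 with rearomatisation to the hydroquinone as driving force (about 15 kcal/mol downhill from 4 plus AcOH), with no oxidant left in this second stage; the closest known reaction types are the base-induced tautomerisation of alkylquinones to quinone methides and the 5a-functionalisation of α-tocopherol through an o-quinone methide, but intermolecular carboxylate capture of an acylquinone-derived quinone methide with the aroyl group as regiocontrol element has not been shown; no stereocentre is formed.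

**Step 3**
Reactants: 6 [2-(2,6-dimethoxybenzoyl)-3,6-dihydroxy-5-methylphenyl]methyl acetate
Product: 7 [2-(2,6-dimethoxybenzoyl)-3-hydroxy-6-methoxy-5-methylphenyl]methyl acetate (preacredinone A)
Conditions: TMSCHN2 (3 equiv), MeOH/PhMe (1:4), 0 °C → rt
Reagents that add atoms: trimethylsilyldiazomethane, C[Si](C)(C)C=[N+]=[N-]
Why: Diazoalkane O-methylation of a phenol: the 3-OH is locked in a hydrogen bond to the ketone and stays inert, the free 6-OH is methylated, and the base-free medium avoids a phenoxide that could expel the neighbouring benzylic acetate; no stereocentre is formed.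

**Compound list**
1 | 2,6-dimethyl-1,4-benzoquinone | CC1=CC(=O)C=C(C)C1=O | starting material
2 | 2,6-dimethoxybenzaldehyde | COc1cccc(OC)c1C=O | starting material
3 | (3,6-dihydroxy-2,4-dimethylphenyl)(2,6-dimethoxyphenyl)methanone | COc1cccc(OC)c1C(=O)c1c(O)cc(C)c(O)c1C | intermediate
4 | 2-(2,6-dimethoxybenzoyl)-3,5-dimethylcyclohexa-2,5-diene-1,4-dione | COc1cccc(OC)c1C(=O)C1=C(C)C(=O)C(C)=CC1=O | intermediate (not isolated)
5 | 3-(2,6-dimethoxybenzoyl)-4-hydroxy-6-methyl-2-methylidenecyclohexa-3,5-dien-1-one | COc1cccc(OC)c1C(=O)C1=C(O)C=C(C)C(=O)C1=C | intermediate (not isolated)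
6 | [2-(2,6-dimethoxybenzoyl)-3,6-dihydroxy-5-methylphenyl]methyl acetate | COc1cccc(OC)c1C(=O)c1c(O)cc(C)c(O)c1COC(C)=O | intermediate
7 | [2-(2,6-dimethoxybenzoyl)-3-hydroxy-6-methoxy-5-methylphenyl]methyl acetate (preacredinone A, achiral) | COc1cccc(OC)c1C(=O)c1c(O)cc(C)c(OC)c1COC(C)=O | target

**Total step count:** 3. **Longest linear sequence:** 3 steps (1 → 3 → 6 → 7).

**Steps most likely to fail** (step 2 is the riskiest, then step 1, then step 3)

Step 1, photo-acylation. The electron-rich, doubly ortho-substituted aldehyde may quench the quinone triplet by electron transfer or couple at oxygen, and conversion may be low. The fallback sets out from 1 and comes back at 3, and it makes the ketone through an ester C–O bond first. Quinone 1 is reduced with aqueous Na2S2O4 (Et2O/H2O, rt) to 2,6-dimethylbenzene-1,4-diol F1. The unhindered 4-OH of F1 is acylated with commercial 2,6-dimethoxybenzoyl chloride (COc1cccc(OC)c1C(Cl)=O; Et3N, CH2Cl2, 0 °C) to give 4-hydroxy-3,5-dimethylphenyl 2,6-dimethoxybenzoate F2. An acid-mediated Fries rearrangement (TfOH, CH2Cl2, 0 °C → rt) then moves the aroyl group to the ortho carbon, the para position being blocked, and gives 3.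

Step 2, the new isomerising acetoxylation. Quinone methide 5 may dimerise, hydrogen exchange between product hydroquinone 6 and unreacted quinone 4 may lead to over-oxidised side-chain products, or the tautomerisation may be too slow under acetate buffering. The fallback uses only known chemistry, sets out from 2 and comes back at 7.
- Commercial 2-methoxy-3-methylbenzoic acid (COc1c(C)cccc1C(=O)O) is lithiated ortho to the carboxylate (s-BuLi 2.2 equiv, TMEDA, THF, −78 °C) to lithium 6-lithio-2-methoxy-3-methylbenzoate F3.
- F3 adds to 2 and, after HCl work-up, gives racemic 6-[(2,6-dimethoxyphenyl)(hydroxy)methyl]-2-methoxy-3-methylbenzoic acid F4.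
- TsOH in refluxing PhMe closes F4 to racemic 3-(2,6-dimethoxyphenyl)-7-methoxy-6-methyl-2-benzofuran-1(3H)-one F5.
- LiAlH4 (THF, 0 °C) opens the lactone to racemic (2,6-dimethoxyphenyl)[2-(hydroxymethyl)-3-methoxy-4-methylphenyl]methanol F6.
- Ac2O/pyridine at 0 °C acetylates only the primary hydroxyl and gives racemic {2-[(2,6-dimethoxyphenyl)(hydroxy)methyl]-6-methoxy-5-methylphenyl}methyl acetate F7.
- Dess–Martin periodinane (CH2Cl2, rt) oxidises the hindered carbinol to [2-(2,6-dimethoxybenzoyl)-6-methoxy-5-methylphenyl]methyl acetate F8, which removes the only stereocentre of this detour.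
- Ketone-directed ortho C–H oxygenation (Pd(OAc)2 5 mol%, PhI(OCOCF3)2, ClCH2CH2Cl, 80 °C) acts on the only free ortho position (ring A has none) and gives [2-(2,6-dimethoxybenzoyl)-6-methoxy-5-methyl-3-(trifluoroacetoxy)phenyl]methyl acetate F9, which aqueous NaHCO3 work-up hydrolyses to 7.

Step 3, selective methylation. The hindered 6-OH may react slowly with TMSCHN2, and any phenoxide formed can expel the neighbouring acetate. The fallback sets out from 6 and comes back at 7, and it carries the benzylic oxygen as a free alcohol, which cannot leave, through the methylation. The acetate of 6 is hydrolysed (LiOH, degassed THF/H2O, 0 °C, then HCl) to (2,6-dimethoxyphenyl)[3,6-dihydroxy-2-(hydroxymethyl)-4-methylphenyl]methanone F10. Classical methylation (MeI, K2CO3, acetone, rt) takes the non-chelated phenol only and gives (2,6-dimethoxyphenyl)[6-hydroxy-2-(hydroxymethyl)-3-methoxy-4-methylphenyl]methanone F11. Ac2O (1.1 equiv) in pyridine/CH2Cl2 at 0 °C acetylates the primary alcohol and leaves the chelated phenol, giving 7.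

**Further compounds**
F1 | step 1 | 2,6-dimethylbenzene-1,4-diol | Cc1cc(O)cc(C)c1O
F2 | step 1 | 4-hydroxy-3,5-dimethylphenyl 2,6-dimethoxybenzoate | COc1cccc(OC)c1C(=O)Oc1cc(C)c(O)c(C)c1
F3 | step 2 | lithium 6-lithio-2-methoxy-3-methylbenzoate | [Li]c1ccc(C)c(OC)c1C(=O)O[Li]
F4 | step 2 | 6-[(2,6-dimethoxyphenyl)(hydroxy)methyl]-2-methoxy-3-methylbenzoic acid (racemic) | COc1cccc(OC)c1C(O)c1ccc(C)c(OC)c1C(=O)O
F5 | step 2 | 3-(2,6-dimethoxyphenyl)-7-methoxy-6-methyl-2-benzofuran-1(3H)-one (racemic) | COc1cccc(OC)c1C1OC(=O)c2c(OC)c(C)ccc12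
F6 | step 2 | (2,6-dimethoxyphenyl)[2-(hydroxymethyl)-3-methoxy-4-methylphenyl]methanol (racemic) | COc1cccc(OC)c1C(O)c1ccc(C)c(OC)c1CO
F7 | step 2 | {2-[(2,6-dimethoxyphenyl)(hydroxy)methyl]-6-methoxy-5-methylphenyl}methyl acetate (racemic) | COc1cccc(OC)c1C(O)c1ccc(C)c(OC)c1COC(C)=O
F8 | step 2 | [2-(2,6-dimethoxybenzoyl)-6-methoxy-5-methylphenyl]methyl acetate | COc1cccc(OC)c1C(=O)c1ccc(C)c(OC)c1COC(C)=O
F9 | step 2 | [2-(2,6-dimethoxybenzoyl)-6-methoxy-5-methyl-3-(trifluoroacetoxy)phenyl]methyl acetate | COc1cccc(OC)c1C(=O)c1c(OC(=O)C(F)(F)F)cc(C)c(OC)c1COC(C)=O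
F10 | step 3 | (2,6-dimethoxyphenyl)[3,6-dihydroxy-2-(hydroxymethyl)-4-methylphenyl]methanone | COc1cccc(OC)c1C(=O)c1c(O)cc(C)c(O)c1CO
F11 | step 3 | (2,6-dimethoxyphenyl)[6-hydroxy-2-(hydroxymethyl)-3-methoxy-4-methylphenyl]methanone | COc1cccc(OC)c1C(=O)c1c(O)cc(C)c(OC)c1CO
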